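The route rests on cutting the CH=C(CH3) double bond that links the stereogenic carbon on chromene C6 to C2 of the benzofuran. A Horner–Wadsworth–Emmons olefination joins both halves and sets the E geometry in one operation. It exploits the position of this alkene between an α-aryl aldehyde carbon and the furan-ring C2 carbon, which stabilises a phosphonate carbanion. The precursors are the (R)-2-(chromen-6-yl)propanal, made by auxiliary-controlled methylation, and a racemic 1-(benzofuran-2-yl)ethylphosphonate whose acetyl group and phenol are masked as a silyl enol ether and an aryl silyl ether, so that fluoride alone releases the target.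

Key step: step 14

Remark on the chemistry: the stereocentre keeps one spatial arrangement from 14 to 31; it is named R in 14, 15 and 16 and S in 30 and 31 only because the alkenyl carbon ranks below the aryl carbon, whereas acyl, CH2OH and CHO rank above it.

Remark on the chemistry: a ketal and acetal pair for the acetyl group and the phenol would need acid to install and to remove, which the electron-rich 2,2-dimethylchromene and the benzofuran-conjugated alkene tolerate poorly; the silyl pair is installed in one basic step and removed in one fluoride step.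

Step 1
Reactants: 1 4-bromo-3-methoxyphenol; 2 3-methylbut-2-enal
Product: 5 6-bromo-7-methoxy-2,2-dimethyl-2H-chromene, via benzodioxaborinine adduct 3 (not isolated), via ortho-quinone methide 4 (not isolated)
Conditions: PhB(OH)2 (1 equiv), AcOH, toluene, reflux, Dean–Stark
Reagents that add atoms: none
Why: Phenylboronic acid templates ortho-hydroxyalkylation of the phenol (adduct 3), which fragments on heating to ortho-quinone methide 4 and closes by oxa-6π electrocyclisation (boronic acid-mediated chromene synthesis); closure should take the ortho carbon para to the methoxy group, not the one flanked by OH and OMe.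

Step 2
Reactants: 5 6-bromo-7-methoxy-2,2-dimethyl-2H-chromene; 6 (2-ethoxy-2-oxoethyl)zinc bromide (commercial solution)
Product: 7 ethyl 2-(7-methoxy-2,2-dimethyl-2H-chromen-6-yl)acetate
Conditions: Pd2(dba)3 (2.5 mol %), XPhos (10 mol %), THF, 65 °C
Reagents that add atoms: none
Why: Negishi-type cross-coupling of a Reformatsky reagent with an aryl bromide (α-arylation of a zinc ester enolate); the neutral zinc enolate spares the chromene and the bulky biaryl phosphine copes with the ortho-methoxy bromide.

Step 3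
Reactants: 7 ethyl 2-(7-methoxy-2,2-dimethyl-2H-chromen-6-yl)acetate
Product: 9 2-(7-methoxy-2,2-dimethyl-2H-chromen-6-yl)acetic acid, via lithium carboxylate 8 (not isolated)
Conditions: LiOH·H2O, THF/MeOH/H2O, 20 °C; then 1 M HCl to pH 3, 0 °C
Reagents that add atoms: lithium hydroxide (its oxygen ends in the carboxyl group), [Li+].[OH-]
Why: Ester saponification under basic conditions that leave the acid-sensitive chromene untouched; the acidification is cold and brief.

Step 4
Reactants: 9 2-(7-methoxy-2,2-dimethyl-2H-chromen-6-yl)acetic acid; 10 (4R)-4-benzyl-1,3-oxazolidin-2-one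
Product: 12 (4R)-4-benzyl-3-[2-(7-methoxy-2,2-dimethyl-2H-chromen-6-yl)acetyl]-1,3-oxazolidin-2-one, via mixed pivalic anhydride 11 (not isolated)
Conditions: pivaloyl chloride, Et3N, THF, −20 °C; then LiCl, 10, −20 to 20 °C
Reagents that add atoms: none
Why: N-acylation of the oxazolidinone through the mixed pivalic anhydride (LiCl/Et3N variant), which avoids an acid chloride and ketene formation from the arylacetic acid; the nucleophile should attack the less hindered arylacetyl carbonyl.

Step 5
Reactants: 12 (4R)-4-benzyl-3-[2-(7-methoxy-2,2-dimethyl-2H-chromen-6-yl)acetyl]-1,3-oxazolidin-2-one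
Product: 14 (4R)-4-benzyl-3-[(2R)-2-(7-methoxy-2,2-dimethyl-2H-chromen-6-yl)propanoyl]-1,3-oxazolidin-2-one, via sodium Z-enolate 13 (not isolated)
Conditions: NaN(SiMe3)2 (1.05 equiv), THF, −78 °C; MeI, −78 to −40 °C; cold AcOH quench
Reagents that add atoms: iodomethane, CI
Why: Evans asymmetric alkylation, in which the C4 benzyl group of the (R)-auxiliary shields one face of the chelated Z-enolate 13 so that iodomethane adds to the other face and sets the new benzylic centre as R; base is kept to a slight excess and the quench is cold because the product is more acidic than 12, and the minor diastereomer would be removed by chromatography or crystallisation.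

Step 6
Reactants: 14 (4R)-4-benzyl-3-[(2R)-2-(7-methoxy-2,2-dimethyl-2H-chromen-6-yl)propanoyl]-1,3-oxazolidin-2-one
Product: 15 (2R)-2-(7-methoxy-2,2-dimethyl-2H-chromen-6-yl)propan-1-ol
Conditions: LiBH4, H2O (1 equiv), Et2O, 0 °C
Reagents that add atoms: none
Why: Reductive cleavage of the N-acyl oxazolidinone with lithium borohydride (hydride attack at the exocyclic carbonyl) gives the primary alcohol without touching the stereocentre and returns the auxiliary.

Step 7
Reactants: 15 (2R)-2-(7-methoxy-2,2-dimethyl-2H-chromen-6-yl)propan-1-ol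
Product: 16 (2R)-2-(7-methoxy-2,2-dimethyl-2H-chromen-6-yl)propanal
Conditions: Dess–Martin periodinane, NaHCO3, CH2Cl2, 0 to 20 °C; used at once
Reagents that add atoms: none
Why: Dess–Martin oxidation of a primary alcohol under buffered, non-basic conditions, chosen because α-aryl aldehydes enolise easily; the aldehyde is filtered through a short pad and taken directly into step 14.

Step 8
Reactants: 17 1-(2,4-dihydroxyphenyl)ethan-1-one
Product: 18 1-(2,4-dihydroxy-5-iodophenyl)ethan-1-one
Conditions: BnMe3N ICl2, NaHCO3, CH2Cl2/MeOH, 20 °C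
Reagents that add atoms: benzyltrimethylammonium dichloroiodate, C[N+](C)(C)Cc1ccccc1.Cl[I-]Cl
Why: Electrophilic aromatic iodination at C5, the accessible carbon ortho to the free 4-hydroxyl and para to the chelated 2-hydroxyl, whereas C3 lies between two oxygens; any 3-iodo isomer would be removed by crystallisation.

Step 9
Reactants: 18 1-(2,4-dihydroxy-5-iodophenyl)ethan-1-one; 19 prop-2-yn-1-ol
Product: 21 1-[6-hydroxy-2-(hydroxymethyl)-1-benzofuran-5-yl]ethan-1-one, via alkynylphenol 20 (not isolated)
Conditions: PdCl2(PPh3)2 (3 mol %), CuI (6 mol %), Et3N, DMF, 60 °C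
Reagents that add atoms: none
Why: Sonogashira coupling followed in the same flask by metal-promoted 5-endo-dig attack of the neighbouring 4-hydroxyl on the alkyne (Sonogashira heteroannulation to a 2-substituted benzofuran); the chelated 2-hydroxyl and the acetyl group should not interfere.

Step 10
Reactants: 21 1-[6-hydroxy-2-(hydroxymethyl)-1-benzofuran-5-yl]ethan-1-one
Product: 22 1-[2-(bromomethyl)-6-hydroxy-1-benzofuran-5-yl]ethan-1-one
Conditions: PBr3 (0.4 equiv), CH2Cl2, 0 °C; used crude
Reagents that add atoms: phosphorus tribromide, BrP(Br)Br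
Why: Conversion of a primary benzofuranylmethanol into its bromide with PBr3 (bromide displacement on the phosphite ester); the hydrogen-bonded phenol and the aryl ketone should be inert at 0 °C.

Step 11
Reactants: 22 1-[2-(bromomethyl)-6-hydroxy-1-benzofuran-5-yl]ethan-1-one
Product: 23 diethyl [(5-acetyl-6-hydroxy-1-benzofuran-2-yl)methyl]phosphonate
Conditions: P(OEt)3 (neat, 5 equiv), 110 °C
Reagents that add atoms: triethyl phosphite, CCOP(OCC)OCC
Why: Michaelis–Arbuzov reaction of a primary benzylic-type bromide, the most reliable case of this reaction; a free phenol tolerates hot trialkyl phosphite, as the preparation of hydroxybenzylphosphonates shows.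

Step 12
Reactants: 23 diethyl [(5-acetyl-6-hydroxy-1-benzofuran-2-yl)methyl]phosphonate
Product: 25 diethyl {[6-{[tert-butyl(dimethyl)silyl]oxy}-5-(1-{[tert-butyl(dimethyl)silyl]oxy}ethenyl)-1-benzofuran-2-yl]methyl}phosphonate, via aryl silyl ether 24 (not isolated)
Conditions: tBuMe2SiOTf (2.6 equiv), Et3N (4 equiv), CH2Cl2, 0 to 20 °C; chromatography on Et3N-treated silica
Reagents that add atoms: tert-butyldimethylsilyl trifluoromethanesulfonate, CC(C)(C)[Si](C)(C)OS(=O)(=O)C(F)(F)F
Why: O-silylation of the phenol and soft enolisation with O-silylation of the methyl ketone (silyl triflate and tertiary amine) give the aryl silyl ether and the silyl enol ether in one operation; this masks the acidic acetyl CH3 and the phenol without acid.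

Step 13
Reactants: 25 diethyl {[6-{[tert-butyl(dimethyl)silyl]oxy}-5-(1-{[tert-butyl(dimethyl)silyl]oxy}ethenyl)-1-benzofuran-2-yl]methyl}phosphonate
Product: 27 diethyl {1-[6-{[tert-butyl(dimethyl)silyl]oxy}-5-(1-{[tert-butyl(dimethyl)silyl]oxy}ethenyl)-1-benzofuran-2-yl]ethyl}phosphonate (racemic), via lithiated phosphonate 26 (not isolated)
Conditions: LiN(iPr)2 (1.05 equiv), THF, −78 °C; MeI (1.1 equiv), −78 to −30 °C
Reagents that add atoms: iodomethane, CI
Why: α-Alkylation of a benzylic-type phosphonate carbanion, the only CH acidic enough once the acetyl group is an enol silane; one equivalent each of base and iodomethane limits dimethylation, and the new centre is racemic and is erased in step 14.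

Step 14
Reactants: 16 (2R)-2-(7-methoxy-2,2-dimethyl-2H-chromen-6-yl)propanal; 27 diethyl {1-[6-{[tert-butyl(dimethyl)silyl]oxy}-5-(1-{[tert-butyl(dimethyl)silyl]oxy}ethenyl)-1-benzofuran-2-yl]ethyl}phosphonate
Product: 30 6-{[tert-butyl(dimethyl)silyl]oxy}-5-(1-{[tert-butyl(dimethyl)silyl]oxy}ethenyl)-2-[(2E,4S)-4-(7-methoxy-2,2-dimethyl-2H-chromen-6-yl)pent-2-en-2-yl]-1-benzofuran, via potassium phosphonate carbanion 28 (not isolated), via β-oxido phosphonate 29 (not isolated)
Conditions: 27 (1.2 equiv), KN(SiMe3)2 (1.1 equiv), THF, −78 °C; then 16 (1.0 equiv), −78 to 20 °C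
Reagents that add atoms: none
Why: KN(SiMe3)2 removes the P–CH proton of 27, the carbanion 28 adds to the aldehyde carbonyl of 16 to give the β-oxido phosphonates 29, and these close to oxaphosphetanes and lose potassium diethyl phosphate by syn elimination. This is a Horner–Wadsworth–Emmons olefination of an aldehyde with a 1-arylethylphosphonate, the standard way to E α-methylstyrene-type alkenes. No ring is closed and no stereocentre is created; one C=C bond is formed. The step needs E geometry and retention of the α-aryl stereocentre: addition of the aryl-stabilised carbanion is reversible, so the adducts equilibrate and elimination should drain the one that places the benzofuran trans to the bulky 1-arylethyl group, giving the alkene in which the benzofuran stays coplanar with the double bond. Epimerisation should be held back by forming the anion completely with less base than phosphonate, so that no free amide meets the aldehyde, and by adding 16 at −78 °C, where carbonyl addition should outrun α-deprotonation. Any Z isomer would be removed by chromatography at the stage of 30 or 31.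

Step 15
Reactants: 30 6-{[tert-butyl(dimethyl)silyl]oxy}-5-(1-{[tert-butyl(dimethyl)silyl]oxy}ethenyl)-2-[(2E,4S)-4-(7-methoxy-2,2-dimethyl-2H-chromen-6-yl)pent-2-en-2-yl]-1-benzofuran
Product: 31 1-{6-hydroxy-2-[(2E,4S)-4-(7-methoxy-2,2-dimethyl-2H-chromen-6-yl)pent-2-en-2-yl]-1-benzofuran-5-yl}ethan-1-one
Conditions: Bu4NF (2.5 equiv), AcOH (2.5 equiv), THF, 0 to 20 °C
Reagents that add atoms: none
Why: Fluoride-induced desilylation cleaves both Si–O bonds (aryl silyl ether and silyl enol ether) while acetic acid protonates the phenoxide and the enolate at once; the methyl ketone is released without aldol side reactions, and nothing present is acidic or basic enough to harm the chromene, move the double bond or touch the stereocentre.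

Compound list
1 | 4-bromo-3-methoxyphenol | COc1cc(O)ccc1Br | starting material
2 | 3-methylbut-2-enal | CC(C)=CC=O | starting material
3 | 6-bromo-7-methoxy-4-(2-methylprop-1-en-1-yl)-2-phenyl-4H-1,3,2-benzodioxaborinine (racemic; not isolated) | COc1cc2OB(c3ccccc3)OC(C=C(C)C)c2cc1Br | intermediate
4 | 4-bromo-3-methoxy-6-(3-methylbut-2-en-1-ylidene)cyclohexa-2,4-dien-1-one (ortho-quinone methide; not isolated) | COC1=CC(=O)C(=CC=C(C)C)C=C1Br | intermediate
5 | 6-bromo-7-methoxy-2,2-dimethyl-2H-chromene | COc1cc2c(cc1Br)C=CC(C)(C)O2 | intermediate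
6 | (2-ethoxy-2-oxoethyl)zinc bromide | CCOC(=O)C[Zn]Br | starting material
7 | ethyl 2-(7-methoxy-2,2-dimethyl-2H-chromen-6-yl)acetate | COc1cc2c(cc1CC(=O)OCC)C=CC(C)(C)O2 | intermediate
8 | lithium 2-(7-methoxy-2,2-dimethyl-2H-chromen-6-yl)acetate (not isolated) | COc1cc2c(cc1CC(=O)[O-])C=CC(C)(C)O2.[Li+] | intermediate
9 | 2-(7-methoxy-2,2-dimethyl-2H-chromen-6-yl)acetic acid | COc1cc2c(cc1CC(=O)O)C=CC(C)(C)O2 | intermediate
10 | (4R)-4-benzyl-1,3-oxazolidin-2-one | O=C1N[C@H](Cc2ccccc2)CO1 | starting material
11 | 2-(7-methoxy-2,2-dimethyl-2H-chromen-6-yl)acetic pivalic anhydride (not isolated) | COc1cc2c(cc1CC(=O)OC(=O)C(C)(C)C)C=CC(C)(C)O2 | intermediate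
12 | (4R)-4-benzyl-3-[2-(7-methoxy-2,2-dimethyl-2H-chromen-6-yl)acetyl]-1,3-oxazolidin-2-one | COc1cc2c(cc1CC(=O)N1[C@H](Cc3ccccc3)COC1=O)C=CC(C)(C)O2 | intermediate
13 | sodium Z-enolate of 12 (not isolated) | COc1cc2c(cc1/C=C(\[O-])N1[C@H](Cc3ccccc3)COC1=O)C=CC(C)(C)O2.[Na+] | intermediate
14 | (4R)-4-benzyl-3-[(2R)-2-(7-methoxy-2,2-dimethyl-2H-chromen-6-yl)propanoyl]-1,3-oxazolidin-2-one | COc1cc2c(cc1[C@@H](C)C(=O)N1[C@H](Cc3ccccc3)COC1=O)C=CC(C)(C)O2 | intermediate
15 | (2R)-2-(7-methoxy-2,2-dimethyl-2H-chromen-6-yl)propan-1-ol | COc1cc2c(cc1[C@@H](C)CO)C=CC(C)(C)O2 | intermediate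
16 | (2R)-2-(7-methoxy-2,2-dimethyl-2H-chromen-6-yl)propanal | COc1cc2c(cc1[C@@H](C)C=O)C=CC(C)(C)O2 | intermediate
17 | 1-(2,4-dihydroxyphenyl)ethan-1-one | CC(=O)c1ccc(O)cc1O | starting material
18 | 1-(2,4-dihydroxy-5-iodophenyl)ethan-1-one | CC(=O)c1cc(I)c(O)cc1O | intermediate
19 | prop-2-yn-1-ol | C#CCO | starting material
20 | 1-[2,4-dihydroxy-5-(3-hydroxyprop-1-yn-1-yl)phenyl]ethan-1-one (not isolated) | CC(=O)c1cc(C#CCO)c(O)cc1O | intermediate
21 | 1-[6-hydroxy-2-(hydroxymethyl)-1-benzofuran-5-yl]ethan-1-one | CC(=O)c1cc2cc(CO)oc2cc1O | intermediate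
22 | 1-[2-(bromomethyl)-6-hydroxy-1-benzofuran-5-yl]ethan-1-one | CC(=O)c1cc2cc(CBr)oc2cc1O | intermediate
23 | diethyl [(5-acetyl-6-hydroxy-1-benzofuran-2-yl)methyl]phosphonate | CCOP(=O)(OCC)Cc1cc2cc(C(C)=O)c(O)cc2o1 | intermediate
24 | diethyl [(5-acetyl-6-{[tert-butyl(dimethyl)silyl]oxy}-1-benzofuran-2-yl)methyl]phosphonate (not isolated) | CCOP(=O)(OCC)Cc1cc2cc(C(C)=O)c(O[Si](C)(C)C(C)(C)C)cc2o1 | intermediate
25 | diethyl {[6-{[tert-butyl(dimethyl)silyl]oxy}-5-(1-{[tert-butyl(dimethyl)silyl]oxy}ethenyl)-1-benzofuran-2-yl]methyl}phosphonate | CCOP(=O)(OCC)Cc1cc2cc(C(=C)O[Si](C)(C)C(C)(C)C)c(O[Si](C)(C)C(C)(C)C)cc2o1 | intermediate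
26 | lithium salt of 25, α-phosphonyl carbanion (not isolated) | CCOP(=O)(OCC)[CH-]c1cc2cc(C(=C)O[Si](C)(C)C(C)(C)C)c(O[Si](C)(C)C(C)(C)C)cc2o1.[Li+] | intermediate
27 | diethyl {1-[6-{[tert-butyl(dimethyl)silyl]oxy}-5-(1-{[tert-butyl(dimethyl)silyl]oxy}ethenyl)-1-benzofuran-2-yl]ethyl}phosphonate (racemic) | CCOP(=O)(OCC)C(C)c1cc2cc(C(=C)O[Si](C)(C)C(C)(C)C)c(O[Si](C)(C)C(C)(C)C)cc2o1 | intermediate
28 | potassium salt of 27, α-phosphonyl carbanion (not isolated) | CCOP(=O)(OCC)[C-](C)c1cc2cc(C(=C)O[Si](C)(C)C(C)(C)C)c(O[Si](C)(C)C(C)(C)C)cc2o1.[K+] | intermediate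
29 | potassium β-oxido phosphonate from 28 and 16 (R at the original centre, mixture at the two new centres; not isolated) | COc1cc2c(cc1[C@@H](C)C([O-])C(C)(P(=O)(OCC)OCC)c1cc3cc(C(=C)O[Si](C)(C)C(C)(C)C)c(O[Si](C)(C)C(C)(C)C)cc3o1)C=CC(C)(C)O2.[K+] | intermediate
30 | 6-{[tert-butyl(dimethyl)silyl]oxy}-5-(1-{[tert-butyl(dimethyl)silyl]oxy}ethenyl)-2-[(2E,4S)-4-(7-methoxy-2,2-dimethyl-2H-chromen-6-yl)pent-2-en-2-yl]-1-benzofuran | COc1cc2c(cc1[C@@H](C)/C=C(\C)c1cc3cc(C(=C)O[Si](C)(C)C(C)(C)C)c(O[Si](C)(C)C(C)(C)C)cc3o1)C=CC(C)(C)O2 | intermediate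
31 | 1-{6-hydroxy-2-[(2E,4S)-4-(7-methoxy-2,2-dimethyl-2H-chromen-6-yl)pent-2-en-2-yl]-1-benzofuran-5-yl}ethan-1-one | COc1cc2c(cc1[C@@H](C)/C=C(\C)c1cc3cc(C(C)=O)c(O)cc3o1)C=CC(C)(C)O2 | target

Total step count: 15.
Longest linear sequence: 9 steps (steps 1 to 7, then 14 and 15); the phosphonate branch has 6 steps (8 to 13).

Steps most likely to fail

Step 14. What may go wrong: the basic phosphonate carbanion may deprotonate the α-aryl aldehyde instead of adding to it, which would erode enantiopurity. The crowded β-oxido phosphonate may also collapse slowly, or the elimination may give too much Z alkene. Fallback: a Julia–Kocienski olefination, which uses a less basic sulfonyl carbanion. It sets out from bromide 22. S-alkylation with 1-phenyl-1H-tetrazole-5-thiol and Et3N in acetone should give the phenyltetrazolyl sulfide F1. Oxidation with H2O2 and catalytic (NH4)6Mo7O24 in ethanol should give the phenyltetrazolyl sulfone F2. Treatment with tBuMe2SiOTf and Et3N, as in step 12, should give the bis-silyl sulfone F3. LiN(SiMe3)2 followed by iodomethane at −78 °C should give the racemic α-methyl sulfone F4. KN(SiMe3)2 in DME at −78 °C followed by aldehyde 16 should then give, by addition, Smiles rearrangement and loss of sulfur dioxide and phenyltetrazolone, compound 30, where the route is rejoined.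

Step 12. What may go wrong: incomplete enolisation and silylation of the hindered, electron-rich ketone, or hydrolysis of the silyl enol ether during work-up, chromatography or step 13. Fallback: masking the ketone as a cyclic ketal. It sets out from 23. tBuMe2SiCl and imidazole in DMF should give the aryl silyl ether 24, now isolated. Ethylene glycol, triethyl orthoformate and catalytic TsOH at 20 °C should give the silyl ether dioxolane phosphonate F5. LiN(iPr)2 and iodomethane should give the α-methyl dioxolane phosphonate F6. KN(SiMe3)2 and aldehyde 16, as in step 14, should give the silyl ether dioxolane alkene F7. Bu4NF in THF at 0 °C should give the phenol dioxolane alkene F8, which is not isolated; brief treatment with dilute aqueous oxalic acid should open the ketal, made very labile by the free ortho hydroxyl, and give 31, where the route is rejoined.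

Step 1. What may go wrong: low conversion of the only moderately activated bromophenol, or ring closure at the ortho carbon between the two oxygens. Fallback: a propargyl ether Claisen sequence. It sets out from 1. O-alkylation with 3-chloro-3-methylbut-1-yne, DBU and catalytic CuCl2 in MeCN at 0 °C should give the aryl dimethylpropargyl ether F9. Heating in N,N-diethylaniline at about 190 °C (aromatic propargyl Claisen rearrangement, 1,5-hydrogen shift and oxa-6π closure through 4) should give 5, where the route is rejoined; a regioisomeric chromene, if formed, would be separated by chromatography.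

Further compounds
F1 | step 14 | phenyltetrazolyl sulfide: 1-[6-hydroxy-2-{[(1-phenyl-1H-tetrazol-5-yl)sulfanyl]methyl}-1-benzofuran-5-yl]ethan-1-one | CC(=O)c1cc2cc(CSc3nnnn3-c3ccccc3)oc2cc1O
F2 | step 14 | phenyltetrazolyl sulfone: 1-[6-hydroxy-2-{[(1-phenyl-1H-tetrazol-5-yl)sulfonyl]methyl}-1-benzofuran-5-yl]ethan-1-one | CC(=O)c1cc2cc(CS(=O)(=O)c3nnnn3-c3ccccc3)oc2cc1O
F3 | step 14 | bis-silyl sulfone: 5-({[6-{[tert-butyl(dimethyl)silyl]oxy}-5-(1-{[tert-butyl(dimethyl)silyl]oxy}ethenyl)-1-benzofuran-2-yl]methyl}sulfonyl)-1-phenyl-1H-tetrazole | CC(C)(C)[Si](C)(C)OC(=C)c1cc2cc(CS(=O)(=O)c3nnnn3-c3ccccc3)oc2cc1O[Si](C)(C)C(C)(C)C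
F4 | step 14 | α-methyl sulfone (racemic): 5-({1-[6-{[tert-butyl(dimethyl)silyl]oxy}-5-(1-{[tert-butyl(dimethyl)silyl]oxy}ethenyl)-1-benzofuran-2-yl]ethyl}sulfonyl)-1-phenyl-1H-tetrazole | CC(C)(C)[Si](C)(C)OC(=C)c1cc2cc(C(C)S(=O)(=O)c3nnnn3-c3ccccc3)oc2cc1O[Si](C)(C)C(C)(C)C
F5 | step 12 | silyl ether dioxolane phosphonate: diethyl {[6-{[tert-butyl(dimethyl)silyl]oxy}-5-(2-methyl-1,3-dioxolan-2-yl)-1-benzofuran-2-yl]methyl}phosphonate | CCOP(=O)(OCC)Cc1cc2cc(C3(C)OCCO3)c(O[Si](C)(C)C(C)(C)C)cc2o1
F6 | step 12 | α-methyl dioxolane phosphonate (racemic): diethyl {1-[6-{[tert-butyl(dimethyl)silyl]oxy}-5-(2-methyl-1,3-dioxolan-2-yl)-1-benzofuran-2-yl]ethyl}phosphonate | CCOP(=O)(OCC)C(C)c1cc2cc(C3(C)OCCO3)c(O[Si](C)(C)C(C)(C)C)cc2o1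
F7 | step 12 | silyl ether dioxolane alkene: 6-{[tert-butyl(dimethyl)silyl]oxy}-2-[(2E,4S)-4-(7-methoxy-2,2-dimethyl-2H-chromen-6-yl)pent-2-en-2-yl]-5-(2-methyl-1,3-dioxolan-2-yl)-1-benzofuran | COc1cc2c(cc1[C@@H](C)/C=C(\C)c1cc3cc(C4(C)OCCO4)c(O[Si](C)(C)C(C)(C)C)cc3o1)C=CC(C)(C)O2
F8 | step 12 | phenol dioxolane alkene: 2-[(2E,4S)-4-(7-methoxy-2,2-dimethyl-2H-chromen-6-yl)pent-2-en-2-yl]-5-(2-methyl-1,3-dioxolan-2-yl)-1-benzofuran-6-ol | COc1cc2c(cc1[C@@H](C)/C=C(\C)c1cc3cc(C4(C)OCCO4)c(O)cc3o1)C=CC(C)(C)O2
F9 | step 1 | aryl dimethylpropargyl ether: 1-bromo-2-methoxy-4-[(2-methylbut-3-yn-2-yl)oxy]benzene | COc1cc(OC(C)(C)C#C)ccc1Br
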